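**Retrosynthetic overview**
1. Target triacid ⇐ desilylation of a 3-O-silyl triacid ⇐ lactone opening and C20 alcohol→acid oxidation of a tetracyclic 19,20-δ-lactone C7 methyl ester.
2. Ring B (five-membered) ⇐ photochemical Wolff ring contraction of a 6-diazo-7-ketone; this forms the key C6–C8 bond.
3. Ring C ⇐ intramolecular acylation of an allylic sulfonyl carbanion (C12–C13), ketone reduction, desulfonylation. Ring D ⇐ palladium-catalysed sulfonyl-trimethylenemethane [3+2] onto an exocyclic 7-oxo enone (C13–C14, C8–C15).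
4. C20 carboxyl ⇐ amide-directed photochemical 1,6-hydrogen-transfer lactonisation (the new step); C3 is inverted through the ketone.
5. Start: andrographolide (rings A and B; C4, C5, C9, C10 bought). Ring order: A/B (bought) → D → C → contraction of B.

Assumption: atom labels follow target (gibberellane) numbering throughout, so the exocyclic CH2 of andrographolide is C14, its side-chain carbons are C11/C12, C13/C15/C16/C17 arrive with the allyl sulfone, and "the face of C20" is the face of the C10 substituent.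

**Step 1**
Reactants: 1 andrographolide
Product: 3 methyl ester diol, via carboxylic acid 2 (not isolated)
Conditions: KMnO4 (2.5 equiv), MgSO4, acetone/H2O, −10 → 0 °C; filter, concentrate; then MeI, DMF, 20 °C
Reagents that add atoms: potassium permanganate, [K+].[O-][Mn](=O)(=O)=O; iodomethane, CI
Why: Permanganate reacts fastest with the polarised, conjugated and unhindered 12,13-alkylidene-lactone double bond, in preference to the isolated exocyclic C8=C14 alkene, and cleaves it through to the C12 carboxylate (permanganate oxidative cleavage), which is O-methylated by SN2 with iodomethane; no stereocentre is touched.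

**Step 2**
Reactants: 3 methyl ester diol
Product: 5 nitrile, via aldehyde 4 (not isolated)
Conditions: 2,2,6,6-tetramethylpiperidin-1-oxyl (10 mol %), PhI(OAc)2 (2.2 equiv), NH4OAc (4 equiv), MeCN/H2O 9:1, 20 °C
Reagents that add atoms: ammonium acetate, [NH4+].CC([O-])=O
Why: The oxoammonium salt oxidises only the primary neopentyl alcohol (secondary 3-OH and alkene untouched) and the aldehyde is trapped by ammonia and oxidised a second time in the same pot (one-pot alcohol-to-nitrile oxidation), which puts C19 at the acid level without ever making a β-keto acid.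

**Step 3**
Reactants: 5 nitrile
Product: 6 keto nitrile
Conditions: Dess–Martin periodinane, NaHCO3, CH2Cl2, 20 °C
Reagents that add atoms: none
Why: Dess–Martin oxidation of the only hydroxyl; C4 is quaternary, so the β-keto nitrile cannot enolise or epimerise.

**Step 4**
Reactants: 6 keto nitrile
Product: 7 axial alcohol
Conditions: LiBH(s-Bu)3, THF, −78 °C; H2O
Reagents that add atoms: none
Why: The bulky hydride attacks the 3-ketone equatorially, past the small axial nitrile, because axial approach is blocked by the axial hydrogens at C1 and C5; this gives the axial 3-alcohol (trans to C19) under control of the C4/C5/C10 centres bought with 1 (Selectride reduction).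

**Step 5**
Reactants: 7 axial alcohol
Product: 8 silyl ether
Conditions: t-BuMe2SiOTf, 2,6-lutidine, CH2Cl2, 0 °C
Reagents that add atoms: tert-butyldimethylsilyl triflate, CC(C)(C)[Si](C)(C)OS(=O)(=O)C(F)(F)F
Why: Silyl triflate silylation of the single hindered alcohol; the ether prevents retro-aldol epimerisation of C3 in every later basic step and keeps the O–H out of steps 7 and 8.

**Step 6**
Reactants: 8 silyl ether
Product: 9 amide
Conditions: [PtH{(PMe2O)2H}(PMe2OH)] (3 mol %), EtOH/H2O 4:1, 80 °C
Reagents that add atoms: water, O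
Why: Neutral platinum-catalysed hydration (Ghaffar–Parkins) converts even tertiary nitriles into primary amides and stops there, leaving the methyl ester, the silyl ether and the alkene alone.

**Step 7**
Reactants: 9 amide
Product: 11 enone, via allylic alcohol 10 (not isolated)
Conditions: SeO2 (0.5 equiv), t-BuOOH, CH2Cl2, 20 °C; then Dess–Martin periodinane, NaHCO3, CH2Cl2, 20 °C
Reagents that add atoms: tert-butyl hydroperoxide, CC(C)(C)OO
Why: The SeO2 ene reaction/[2,3]-shift hydroxylates the ring CH2 (C7) next to the 1,1-disubstituted alkene (CH2 before CH) and leaves the double bond exocyclic, and Dess–Martin oxidation of the allylic alcohol gives the α-methylene ketone needed for steps 10 and 13.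

**Step 8**
Reactants: 11 enone
Product: 13 lactone enone, via cyclic imidate 12 (not isolated)
Conditions: PhI(OAc)2 (1.6 equiv), I2 (1.0 equiv), NaHCO3, CH2Cl2, white LED, 25 °C; aq. Na2S2O3; then THF/H2O, AcOH (cat.), 20 °C
Reagents that add atoms: water, O
Why: Proposed new method: N-iodination by acetyl hypoiodite and visible-light N–I homolysis give an electrophilic amidyl radical held 1,3-diaxial to the C20 methyl, so a 1,6-hydrogen transfer through a seven-membered transition state should win (the 1,5 candidates are the axial C–H bonds at C2 and C6, of which C6–H is α to the C7 ketone and C2–H lies next to the silyloxy-bearing carbon, both polarity-mismatched for the electrophilic radical), after which iodine capture of the C20 radical and oxidative C–O closure by the amide oxygen give the cyclic imidate that hydrolyses to the δ-lactone; the closest known reactions are the Barton/Suárez N-iodoamide lactonisation (1,5-transfer to γ-lactones) and the Hofmann–Löffler–Freytag functionalisation of C20 from C19 nitrogen radicals in diterpenoid alkaloid synthesis.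

**Step 9**
Reactants: 14 3-chloro-2-(chloromethyl)prop-1-ene; 15 sodium benzenesulfinate
Product: 16 allyl sulfone
Conditions: 14 (3 equiv), MeOH, 65 °C
Reagents that add atoms: none
Why: SN2 S-alkylation of the sulfinate by one allylic chloride; the excess of dichloride keeps bis-substitution low.

**Step 10**
Reactants: 13 lactone enone; 16 allyl sulfone
Product: 17 spiro ketone
Conditions: Pd(PPh3)4 (5 mol %), Cs2CO3 (1.5 equiv), THF, 50 °C
Reagents that add atoms: none
Why: Zerovalent palladium ionises the allylic chloride and carbonate removes the α-sulfonyl proton to give a sulfonyl-trimethylenemethane–palladium zwitterion, whose sulfonyl-bearing carbon adds to the enone CH2 (C13–C14) and whose allyl terminus is then attacked by the C8 enolate from the face opposite the axial C20 (C8–C15), setting quaternary C8 (Trost/Tsuji–Shimizu [3+2] methylenecyclopentane annulation of an α-methylene ketone).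

**Step 11**
Reactants: 17 spiro ketone
Product: 19 hydroxy sulfone, via β-keto sulfone 18 (not isolated)
Conditions: LiN(SiMe3)2 (2.2 equiv), THF, −78 → −20 °C; AcOH; then NaBH4, MeOH, −40 °C
Reagents that add atoms: none
Why: The allylic α-sulfonyl C–H is the most acidic site, so its carbanion acylates the CH2CO2Me ester in a 6-exo Claisen-type closure of ring C (C12–C13, driven by enolisation towards C11), and NaBH4 then reduces the activated α-sulfonyl ketone faster than the neopentyl C7 ketone and from the face away from the axial C9–C10 bond, giving the axial 12-alcohol.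

**Step 12**
Reactants: 19 hydroxy sulfone
Product: 20 keto alcohol
Conditions: 6% Na(Hg), Na2HPO4, MeOH/THF, −20 °C
Reagents that add atoms: none
Why: Single-electron reductive desulfonylation; the bridgehead carbon cannot eliminate (Bredt) and is simply protonated, its configuration being fixed by the bicyclo[3.2.1]octane.

**Step 13**
Reactants: 20 keto alcohol
Product: 22 diazo ketone, via bis(trifluoroacetyl) compound 21 (not isolated)
Conditions: LiN(SiMe3)2 (2.5 equiv), THF, −78 °C; CF3CO2CH2CF3; then MsN3, Et3N, H2O, MeCN, 20 °C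
Reagents that add atoms: methanesulfonyl azide, CS(=O)(=O)N=[N+]=[N-]
Why: Danheiser detrifluoroacetylative diazo transfer: C6 is the only enolisable position of the C7 ketone (C8 is quaternary), and the O-trifluoroacetate formed at O12 is hydrolysed in the aqueous amine stage.

**Step 14**
Reactants: 22 diazo ketone
Product: 25 methyl ester, via ketene 23 (not isolated), via 6-epi ester 24 (not isolated)
Conditions: hν (365 nm), MeOH, 20 °C; then NaOMe (0.5 equiv), MeOH, 50 °C; AcOH
Reagents that add atoms: methanol, CO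
Why: Photochemical Wolff rearrangement: loss of N2 with 1,2-shift of quaternary C8 (retention) from C7 to C6 forges the C6–C8 bond and contracts ring B to the cyclopentane, methanol traps the ketene, and methoxide equilibrates the enolisable C6 centre to the ester trans to the axial C19/C20 carbons.

**Step 15**
Reactants: 25 methyl ester
Product: 27 silyl triacid, via hydroxy diacid 26 (not isolated)
Conditions: KOH (10 equiv), dioxane/H2O 1:1, 95 °C; cool, NaHCO3 to pH 8–9; 2,2,6,6-tetramethylpiperidin-1-oxyl (0.3 equiv), PhI(OAc)2 (3 equiv), MeCN/H2O, 0 → 20 °C; 1 M HCl to pH 3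
Reagents that add atoms: potassium hydroxide, [K+].[OH-]; water, O
Why: Hydroxide opens the hindered δ-lactone and cleaves the methyl ester (the silyl ether prevents retro-aldol loss of the C3 configuration), and the oxoammonium oxidant then takes the only primary alcohol (C20) through to the acid while the hindered axial 12-OH and the 1,1-disubstituted alkene are left (chemoselective nitroxyl oxidation).

**Step 16**
Reactants: 27 silyl triacid
Product: 28 target gibberellin
Conditions: HF·pyridine, THF, 40 °C
Reagents that add atoms: none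
Why: Fluoride-mediated cleavage of the Si–O bond; acids, alcohols and the exocyclic alkene do not react with buffered HF.

**Compound list**
1 | andrographolide | C[C@@]12CC[C@H]([C@@]([C@H]1CCC(=C)[C@H]2C/C=C/3\[C@@H](COC3=O)O)(C)CO)O | starting material
2 | carboxylic acid 2: decalin of 1 unchanged (3-OH equatorial and cis to 19-CH2OH, C4 and C10 methyls, exocyclic C8=CH2, H5 and H9 trans to the C10 methyl), C9 side chain cut to CH2CO2H; carried as potassium salt | C[C@@]1(CO)[C@H](O)CC[C@]2(C)[C@@H]1CCC(=C)[C@H]2CC(=O)O | intermediate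
3 | methyl ester diol 3: methyl ester of 2 | C[C@@]1(CO)[C@H](O)CC[C@]2(C)[C@@H]1CCC(=C)[C@H]2CC(=O)OC | intermediate
4 | aldehyde 4: C19 aldehyde of 3 | C[C@@]1(C=O)[C@H](O)CC[C@]2(C)[C@@H]1CCC(=C)[C@H]2CC(=O)OC | intermediate
5 | nitrile 5: C19 nitrile (axial on C4, cis to the C10 methyl), 3-OH equatorial | C[C@@]1(C#N)[C@H](O)CC[C@]2(C)[C@@H]1CCC(=C)[C@H]2CC(=O)OC | intermediate
6 | keto nitrile 6: 3-ketone | C[C@@]1(C#N)C(=O)CC[C@]2(C)[C@@H]1CCC(=C)[C@H]2CC(=O)OC | intermediate
7 | axial alcohol 7: 3-OH axial, trans to the nitrile and cis to the C4 methyl | C[C@@]1(C#N)[C@@H](O)CC[C@]2(C)[C@@H]1CCC(=C)[C@H]2CC(=O)OC | intermediate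
8 | silyl ether 8: 3-O-tert-butyldimethylsilyl ether of 7 | C[C@@]1(C#N)[C@@H](O[Si](C)(C)C(C)(C)C)CC[C@]2(C)[C@@H]1CCC(=C)[C@H]2CC(=O)OC | intermediate
9 | amide 9: C19 primary carboxamide | C[C@@]1(C(N)=O)[C@@H](O[Si](C)(C)C(C)(C)C)CC[C@]2(C)[C@@H]1CCC(=C)[C@H]2CC(=O)OC | intermediate
10 | allylic alcohol 10: 7-OH trans to the C10 methyl, exocyclic alkene kept | C[C@@]1(C(N)=O)[C@@H](O[Si](C)(C)C(C)(C)C)CC[C@]2(C)[C@@H]1C[C@H](O)C(=C)[C@H]2CC(=O)OC | intermediate
11 | enone 11: 7-ketone conjugated with exocyclic C8=CH2 | C[C@@]1(C(N)=O)[C@@H](O[Si](C)(C)C(C)(C)C)CC[C@]2(C)[C@@H]1CC(=O)C(=C)[C@H]2CC(=O)OC | intermediate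
12 | cyclic imidate 12: C19(=NH)–O–C20H2 bridge between C4 and C10 | C[C@@]12C(=N)OC[C@@]3(CC[C@@H]1O[Si](C)(C)C(C)(C)C)[C@@H]2CC(=O)C(=C)[C@H]3CC(=O)OC | intermediate
13 | lactone enone 13: 19,20-δ-lactone (C19 carbonyl, O on C20) | C[C@@]12C(=O)OC[C@@]3(CC[C@@H]1O[Si](C)(C)C(C)(C)C)[C@@H]2CC(=O)C(=C)[C@H]3CC(=O)OC | intermediate
14 | 3-chloro-2-(chloromethyl)prop-1-ene | C=C(CCl)CCl | starting material
15 | sodium benzenesulfinate | [Na+].[O-]S(=O)c1ccccc1 | starting material
16 | allyl sulfone 16: 2-(chloromethyl)-3-(phenylsulfonyl)prop-1-ene | C=C(CCl)CS(=O)(=O)c1ccccc1 | intermediate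
17 | spiro ketone 17: 3-methylenecyclopentane spiro at C8 (C14 on the face of C20, C15 on the opposite face), PhSO2 on C13 (epimer mixture, one drawn), 7-ketone, CH2CO2Me on C9 | C[C@@]12C(=O)OC[C@@]3(CC[C@@H]1O[Si](C)(C)C(C)(C)C)[C@@H]2CC(=O)[C@@]4(C[C@H](S(=O)(=O)c5ccccc5)C(=C)C4)[C@H]3CC(=O)OC | intermediate
18 | β-keto sulfone 18: ring C closed, 12-ketone, quaternary C13 bearing PhSO2 | C[C@@]12C(=O)OC[C@@]3(CC[C@@H]1O[Si](C)(C)C(C)(C)C)[C@@H]2CC(=O)[C@]45C[C@](S(=O)(=O)c6ccccc6)(C(=C)C4)C(=O)C[C@@H]35 | intermediate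
19 | hydroxy sulfone 19: 12-OH axial, syn to the C9–C10 bond and anti to the C15–C16 bridge | C[C@@]12C(=O)OC[C@@]3(CC[C@@H]1O[Si](C)(C)C(C)(C)C)[C@@H]2CC(=O)[C@]45C[C@](S(=O)(=O)c6ccccc6)(C(=C)C4)[C@@H](O)C[C@@H]35 | intermediate
20 | keto alcohol 20: C13–H, 7-ketone, 12-OH, 16-methylene | C[C@@]12C(=O)OC[C@@]3(CC[C@@H]1O[Si](C)(C)C(C)(C)C)[C@@H]2CC(=O)[C@]45C[C@H](C(=C)C4)[C@@H](O)C[C@@H]35 | intermediate
21 | bis(trifluoroacetyl) compound 21: C6 trifluoroacetyl (chelated enol) and 12-O-trifluoroacetate | C[C@@]12C(=O)OC[C@@]3(CC[C@@H]1O[Si](C)(C)C(C)(C)C)[C@@H]2/C(=C(/O)C(F)(F)F)C(=O)[C@]45C[C@H](C(=C)C4)[C@@H](OC(=O)C(F)(F)F)C[C@@H]35 | intermediate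
22 | diazo ketone 22: 6-diazo-7-ketone | C[C@@]12C(=O)OC[C@@]3(CC[C@@H]1O[Si](C)(C)C(C)(C)C)[C@@H]2C(=[N+]=[N-])C(=O)[C@]45C[C@H](C(=C)C4)[C@@H](O)C[C@@H]35 | intermediate
23 | ketene 23: ring B contracted, C6=C7=O | C[C@@]12C(=O)OC[C@@]3(CC[C@@H]1O[Si](C)(C)C(C)(C)C)[C@@H]2C(=C=O)[C@]45C[C@H](C(=C)C4)[C@@H](O)C[C@@H]35 | intermediate
24 | 6-epi ester 24: C7 methyl ester on the face of C20 | C[C@@]12C(=O)OC[C@@]3(CC[C@@H]1O[Si](C)(C)C(C)(C)C)[C@@H]2[C@@H](C(=O)OC)[C@]45C[C@H](C(=C)C4)[C@@H](O)C[C@@H]35 | intermediate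
25 | methyl ester 25: C7 methyl ester trans to C19/C20, 19,20-lactone, 3-O-silyl, 12-OH | C[C@@]12C(=O)OC[C@@]3(CC[C@@H]1O[Si](C)(C)C(C)(C)C)[C@@H]2[C@H](C(=O)OC)[C@]45C[C@H](C(=C)C4)[C@@H](O)C[C@@H]35 | intermediate
26 | hydroxy diacid 26: C7 and C19 acids, 20-CH2OH, 3-O-silyl; present as dipotassium salt | C[C@@]1(C(=O)O)[C@@H](O[Si](C)(C)C(C)(C)C)CC[C@]2(CO)[C@@H]1[C@H](C(=O)O)[C@]34C[C@H](C(=C)C3)[C@@H](O)C[C@@H]24 | intermediate
27 | silyl triacid 27: 3-O-tert-butyldimethylsilyl ether of the target gibberellin | C[C@@]1(C(=O)O)[C@@H](O[Si](C)(C)C(C)(C)C)CC[C@]2(C(=O)O)[C@@H]1[C@H](C(=O)O)[C@]34C[C@H](C(=C)C3)[C@@H](O)C[C@@H]24 | intermediate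
28 | target gibberellin 28: the gibberellin named in the task, a C7/C19/C20 triacid with axial 3-OH (trans to C19), axial 12-OH and 16-methylene | C=C1C[C@]23C[C@H]1[C@@H](O)C[C@H]2[C@]1(C(=O)O)CC[C@H](O)[C@@](C)(C(=O)O)[C@H]1[C@@H]3C(=O)O | target

**Totals and risks**
Total step count: 16. Longest linear sequence: 15 (steps 1–8 and 10–16 from andrographolide; step 9 prepares the annulating reagent).

The three steps most likely to fail:

Step 8 (the proposed new lactonisation). The 1,6-hydrogen transfer may lose to Hofmann-type rearrangement or to abstraction at C2. The fallback uses known chemistry, sets out from 11 and returns at 13. Nitrosative hydrolysis of the primary amide (t-BuONO, AcOH, 50 °C) gives the C19 carboxylic acid F3. (PhO)2P(O)N3 and Et3N give the acyl azide F4. Irradiation at 254 nm gives, by acyl-nitrene insertion into the 1,3-diaxial C20–H (the classical route to C20-functionalised diterpenoids from C19 acyl azides, modest yield beside Curtius product), the 19,20-δ-lactam F5. N2O4/NaOAc converts this into the N-nitroso lactam F6, which on warming in toluene undergoes the nitrosoamide rearrangement with loss of nitrogen to the lactone 13.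

Step 1 (chemoselective permanganate cleavage beside the exocyclic alkene). The fallback sets out from 1 and returns at 2. MnO2 in CH2Cl2 oxidises only the allylic 14-OH and gives 14-dehydroandrographolide F1, an alkylidene tetronic acid. Aqueous NaHCO3/THF at 40 °C cleaves it by retro-Knoevenagel hydrolysis to the C12 aldehyde F2. Pinnick oxidation (NaClO2, NaH2PO4, 2-methyl-2-butene) gives the acid 2, which is methylated to 3 as in step 1.

Step 15 (hydrolysis of the hindered C7 ester and selective oxidation beside the free 12-OH). The fallback sets out from 25 and returns at 28. t-BuMe2SiOTf/2,6-lutidine also silylates the 12-OH and gives the bis-silyl ether F7, so that no selectivity between alcohols is needed. KOH in dioxane/H2O at 95 °C, then NaClO2 with catalytic NaOCl and 2,2,6,6-tetramethylpiperidin-1-oxyl at pH 6.7, gives the bis-silyl triacid F8. HF·pyridine removes both silyl groups to give 28.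

**Further compounds**
F1 | step 1 | 14-dehydroandrographolide (14-ketone, alkylidene tetronic acid) | C[C@@]1(CO)[C@H](O)CC[C@]2(C)[C@@H]1CCC(=C)[C@H]2C/C=C3/C(=O)OCC3=O
F2 | step 1 | C12 aldehyde (C9–CH2CHO, 3,19-diol, exocyclic alkene) | C[C@@]1(CO)[C@H](O)CC[C@]2(C)[C@@H]1CCC(=C)[C@H]2CC=O
F3 | step 8 | C19 carboxylic acid of enone 11 | C[C@@]1(C(=O)O)[C@@H](O[Si](C)(C)C(C)(C)C)CC[C@]2(C)[C@@H]1CC(=O)C(=C)[C@H]2CC(=O)OC
F4 | step 8 | C19 acyl azide | C[C@@]1(C(=O)N=[N+]=[N-])[C@@H](O[Si](C)(C)C(C)(C)C)CC[C@]2(C)[C@@H]1CC(=O)C(=C)[C@H]2CC(=O)OC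
F5 | step 8 | 19,20-δ-lactam | C[C@@]12C(=O)NC[C@@]3(CC[C@@H]1O[Si](C)(C)C(C)(C)C)[C@@H]2CC(=O)C(=C)[C@H]3CC(=O)OC
F6 | step 8 | N-nitroso 19,20-δ-lactam | C[C@@]12C(=O)N(N=O)C[C@@]3(CC[C@@H]1O[Si](C)(C)C(C)(C)C)[C@@H]2CC(=O)C(=C)[C@H]3CC(=O)OC
F7 | step 15 | 3,12-bis-O-silyl methyl ester lactone | C[C@@]12C(=O)OC[C@@]3(CC[C@@H]1O[Si](C)(C)C(C)(C)C)[C@@H]2[C@H](C(=O)OC)[C@]45C[C@H](C(=C)C4)[C@@H](O[Si](C)(C)C(C)(C)C)C[C@@H]35
F8 | step 15 | 3,12-bis-O-silyl triacid | C[C@@]1(C(=O)O)[C@@H](O[Si](C)(C)C(C)(C)C)CC[C@]2(C(=O)O)[C@@H]1[C@H](C(=O)O)[C@]34C[C@H](C(=C)C3)[C@@H](O[Si](C)(C)C(C)(C)C)C[C@@H]24
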